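**Retrosynthetic overview** (locants are those of the target: ring carbons C1–C10, lactone carbons C11–C13)
1. The structural feature used is the cis C4=C5 alkene lying between the oxygen-bearing C3 and C6: it is the middle double bond of a C2=C3–C4=C5–C6=C7 triene, so the C2–C7 bond can be hidden as the bond shared by ring A (C2–C7) and ring B (C7–C8–C9–C10–C1–C2) of a cis-decalin diene.
2. Target ⇒ Mannich base of the lactone (masked C13 methylene), C8 tiglate, C3 carbinol from a C3–O–C10 hemiketal, lactone from C6 reduction onto a C7 acetic ester.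
3. The cis C1=C2 alkene ⇒ syn-elimination inside a temporary five-membered C3–O–C10 ketal, built on the C2-selanyl ketone obtained by trapping the ring-opened triene cold.
4. Ten-membered triene ⇒ photochemical opening of the 3,6-bis(silyloxy) diene of the decalin ⇒ Diels–Alder adduct of 2-bromo-5-methylbenzoquinone and a 1-silyloxy-3-methylbutadiene, then C7 radical alkylation, enedione reduction, C10 hydration, silylation.
5. Ring order: ring A (quinone) → ring B (Diels–Alder) → ten-membered ring (C2–C7 cleavage) → temporary oxolane bridge → lactone.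

Key step: step 9

Assumption: the (S)-oxazaborolidinium catalyst is taken to give adduct 6 with the absolute configuration drawn; if the sense of induction is the opposite, the (R)-catalyst is used.

Remark: CIP descriptors change along the route with substituent priorities; the spatial arrangement at C8 and C10 is constant from 10 onward, and at C7 from 14 onward.

**Step 1**
Reactants: 1 1,4-dimethoxy-2-methylbenzene
Product: 2 1-bromo-2,5-dimethoxy-4-methylbenzene
Conditions: NBS, MeCN, 0 °C → rt
Reagents that add atoms: N-bromosuccinimide O=C1CCC(=O)N1Br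
Why: Electrophilic aromatic bromination, which should go to the position para to the methyl group and ortho to a methoxy group as the most activated and least hindered site.

**Step 2**
Reactants: 2 1-bromo-2,5-dimethoxy-4-methylbenzene
Product: 3 2-bromo-5-methyl-1,4-benzoquinone
Conditions: (NH4)2Ce(NO3)6, MeCN/H2O, 0 °C
Reagents that add atoms: water O
Why: Oxidative demethylation of a hydroquinone dimethyl ether by tetravalent cerium, in which water attacks the oxidised ring and methanol leaves, with the aryl bromide inert.

**Step 3**
Reactants: 4 3-methylbut-2-enal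
Product: 5 (E)-1-(tert-butyldimethylsilyloxy)-3-methylbuta-1,3-diene
Conditions: TBSOTf, Et3N, Et2O, 0 °C → rt
Reagents that add atoms: tert-butyldimethylsilyl trifluoromethanesulfonate CC(C)(C)[Si](C)(C)OS(=O)(=O)C(F)(F)F
Why: Vinylogous soft enolisation, in which O-silylation of the enal and loss of a γ-methyl proton to the amine give the dienyl silyl ether, mainly as the E isomer that is the reactive one in step 4.

**Step 4**
Reactants: 3 2-bromo-5-methyl-1,4-benzoquinone; 5 (E)-1-(tert-butyldimethylsilyloxy)-3-methylbuta-1,3-diene
Product: 6 cis-fused bromo enedione (2R,7R,8R)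
Conditions: (S)-1-(2-methylphenyl)-3,3-diphenyltetrahydro-1H,3H-pyrrolo[1,2-c][1,3,2]oxazaborole·HNTf2 (20 mol %), CH2Cl2, −78 °C, dark
Reagents that add atoms: none
Why: Catalytic enantioselective Diels–Alder reaction at the brominated quinone double bond, in which the bromine and the Lewis acid on the C6 carbonyl direct the silyloxy-bearing diene terminus to C7 and the CH2 terminus to C2, endo addition places the C8 silyloxy group cis to the ring-A carbons (trans to Br), and the catalyst face sets C2, C7 and C8 together.

**Step 5**
Reactants: 6 cis-fused bromo enedione; 7 1-(tert-butyldimethylsilyloxy)-1-methoxyethene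
Product: 8 cis-fused enedione ester (2S,7S,8R)
Conditions: CuBr (10 mol %), tris(2-pyridylmethyl)amine (10 mol %), 7 (3 equiv), MeCN, 40 °C, dark
Reagents that add atoms: none
Why: Kharasch-type atom-transfer radical alkylation, in which monovalent copper abstracts bromine, the electrophilic tertiary C7 radical adds to the CH2 terminus of the electron-rich ketene acetal, and the dioxygenated radical is oxidised by the divalent copper bromide and collapses to the methyl ester with loss of the silyl bromide; the C7–C11 bond should form on the face that held bromine, anti to the C8 silyloxy group (a centre erased in step 9).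

**Step 6**
Reactants: 8 cis-fused enedione ester
Product: 9 cis-fused saturated dione ester (C4 epimers)
Conditions: Zn, AcOH, CH2Cl2, rt
Reagents that add atoms: none
Why: Dissolving-metal conjugate reduction of the ene-1,4-dione, needed because the enedione would not survive the hydrogen-atom-transfer conditions of step 7; C4 forms as a mixture that is erased in step 8, and the isolated alkene, ester and silyl ether should be untouched.

**Step 7**
Reactants: 9 cis-fused saturated dione ester
Product: 10 C10 tertiary alcohol (2S,7S,8R,10S)
Conditions: Co(acac)2 (20 mol %), PhSiH3, O2 (1 atm), THF, rt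
Reagents that add atoms: dioxygen O=O
Why: Mukaiyama hydration (hydrogen-atom transfer to C9, Markovnikov C10 radical, capture by O2, reduction of the peroxide), in which O2 should approach C10 on the ring-B face anti to the C8 silyloxy group, where it meets only axial hydrogens at C8 and C2, giving the C8/C10 trans pattern.

**Step 8**
Reactants: 10 C10 tertiary alcohol
Product: 11 tris(trimethylsilyl) diene (2S,7S,8R,10S)
Conditions: TMSOTf (4 equiv), Et3N, CH2Cl2, 0 °C
Reagents that add atoms: trimethylsilyl trifluoromethanesulfonate C[Si](C)(C)OS(=O)(=O)C(F)(F)F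
Why: Soft enolisation and O-silylation, in which the C6 ketone can enolise only towards C5 (C7 is quaternary), C4–H is then both α to the C3 carbonyl and allylic so that C3 enolises into conjugation rather than towards C2, and the tertiary hydroxyl is silylated in the same operation.

**Step 9**
Reactants: 11 tris(trimethylsilyl) diene
Product: 12 ten-membered triene (8R,10S), kept in solution at −78 °C
Conditions: hν (300 nm), pentane/Et2O, −78 °C, Pyrex, degassed
Reagents that add atoms: none
Why: Excitation of the 3,6-bis(silyloxy)cyclohexa-1,3-diene of ring A (C3=C4–C5=C6) triggers a six-electron conrotatory electrocyclic ring opening that breaks the C2–C7 σ bond common to rings A and B. The closest known reaction type is the photochemical opening of ring-fused cyclohexa-1,3-dienes to medium-ring trienes, as in the provitamin D to previtamin D conversion and the opening of bicyclo[4.4.0]deca-2,4-dienes to cyclodeca-1,3,5-trienes. No ring is closed by bond formation: the ten-membered ring appears because the one bond crossing its middle is cut. No stereocentre is created (C2 and C7 become trigonal, C8 and C10 are untouched), and the former s-cis single bond C4–C5 of the six-membered diene must emerge as the cis C4=C5 alkene, the only geometry the target needs from this step. From the cis-fused precursor conrotation leaves one of the two new enol ether double bonds ring-trans (drawn at C6=C7; the other mode serves equally), and both enol ethers are consumed in step 10, so their geometry does not matter. The selectivity needed is ring opening over thermal disrotatory reclosure and secondary photochemistry, secured by working at −78 °C at 300 nm, where the donor-substituted diene should absorb more strongly than the twisted triene, and by trapping the triene cold.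

**Step 10**
Reactants: 12 ten-membered triene
Product: 14 selanyl methyl ketal keto ester (3S,7R,8R,10R; C2 epimers), via C2-selanyl ketone 13 (not isolated)
Conditions: PhSeCl (1.0 equiv), THF, −78 °C; then pyridine, MeOH, PPTS (cat.), −78 → 0 °C
Reagents that add atoms: phenylselenyl chloride Cl[Se]c1ccccc1; methanol CO
Why: α-Selenenylation of a silyl enol ether, fast at −78 °C, should pick the unhindered C2 terminus over the fully substituted C7 and so break the triene before it can reclose, after which methanolysis protonates C7 from the ring periphery (the needed epimer has H-7 cis to H-8, and the centre stays epimerisable beside the C6 ketone) and lets the freed C10 hydroxyl close onto the C3 ketone as a five-membered methyl ketal whose bridge face is fixed by C10.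

**Step 11**
Reactants: 14 selanyl methyl ketal keto ester
Product: 16 selanyl cis-fused lactone (3S,6S,7S,8R,10R), via C6 hydroxy ester 15 (not isolated)
Conditions: NaBH4, CeCl3·7H2O, MeOH, −78 °C; then PPTS (cat.), PhH, 40 °C
Reagents that add atoms: none
Why: Luche 1,2-reduction of the enone carbonyl followed by lactonisation of the γ-hydroxy ester, in which hydride should add to C6 on the face away from the C7 acetic ester and the C8 silyloxy group, placing the C6 oxygen cis to the side chain so that the cis-fused lactone closes and C7 is locked.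

**Step 12**
Reactants: 16 selanyl cis-fused lactone
Product: 18 dihydrofuran ketal lactone (3R,6S,7S,8R,10R), via selenoxide 17 (not isolated)
Conditions: mCPBA (1.0 equiv), CH2Cl2, −78 °C; then iPr2NH, → rt
Reagents that add atoms: none
Why: Selenoxide syn-elimination, which can only take a C1 hydrogen and occurs inside the five-membered ketal ring, so that the new C1=C2 alkene is an endocyclic dihydrofuran double bond and therefore cis in the ten-membered ring; C10 is quaternary, so no furan can form.

**Step 13**
Reactants: 18 dihydrofuran ketal lactone; 19 N,N-dimethylmethyleneiminium iodide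
Product: 20 Mannich base (C11 epimers)
Conditions: LiN(SiMe3)2, THF, −78 °C; then 19, −78 → 0 °C
Reagents that add atoms: none
Why: Mannich reaction of the lactone lithium enolate with Eschenmoser's salt, the first stage of the Eschenmoser methylenation, run while the ketal masks both the C3 carbonyl and the C10 hydroxyl so that no acidic proton competes; the C11 centre is erased in step 18.

**Step 14**
Reactants: 20 Mannich base
Product: 21 C8 alcohol (3R,6S,7R,8R,10R)
Conditions: Bu4NF, AcOH, THF, 0 °C → rt
Reagents that add atoms: none
Why: Fluoride cleavage of the secondary silyl ether, buffered with acetic acid so that the C8 alkoxide does not translactonise and the Mannich base does not eliminate; the methyl ketal is stable to fluoride.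

**Step 15**
Reactants: 21 C8 alcohol; 22 (E)-2-methylbut-2-enoyl chloride
Product: 23 C8 tiglate
Conditions: Et3N, DMAP (cat.), CH2Cl2, 0 °C → rt
Reagents that add atoms: none
Why: Acylation of the only free hydroxyl by DMAP-catalysed acyl transfer, the C3 and C10 oxygens being tied up in the ketal; the E (tiglate) geometry is the stable one and should not isomerise.

**Step 16**
Reactants: 23 C8 tiglate
Product: 24 C3–O–C10 hemiketal
Conditions: PPTS, acetone/H2O, rt
Reagents that add atoms: water O
Why: Hydrolysis of a doubly allylic mixed ketal, which ionises readily under mild acid and cannot aromatise because C10 is quaternary, while the lactone, the tiglate and the protonated amine should be unaffected.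

**Step 17**
Reactants: 24 C3–O–C10 hemiketal
Product: 25 diol Mannich base (3R,6S,7R,8R,10R)
Conditions: NaBH4, CeCl3·7H2O, MeOH, −40 °C
Reagents that add atoms: none
Why: Luche 1,2-reduction of the cis γ-hydroxy dienone that is in equilibrium with the hemiketal, in which trivalent cerium is expected to bridge the C10 hydroxyl and the C3 carbonyl held on one side by the cis C1=C2 alkene, so that hydride attacks from the ring periphery and the new C3 hydroxyl ends syn to the C10 hydroxyl; the α-methylene lactone is still masked, so conjugate reduction is not an issue.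

**Step 18**
Reactants: 25 diol Mannich base
Product: 27 target CNP0262559.2, via trimethylammonium iodide 26 (not isolated)
Conditions: MeI, THF, rt; then aq NaHCO3, rt
Reagents that add atoms: none
Why: Quaternisation of the amine and E1cB loss of trimethylamine, the closing stages of the Eschenmoser methylenation, should unveil the C11=C13 methylene under conditions that leave the two free hydroxyls, the tiglate and both cis alkenes untouched.

**Compound list**
1 | 1,4-dimethoxy-2-methylbenzene | COc1ccc(OC)c(C)c1 | starting material
2 | 1-bromo-2,5-dimethoxy-4-methylbenzene | COc1cc(Br)c(OC)cc1C | intermediate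
3 | 2-bromo-5-methyl-1,4-benzoquinone | CC1=CC(=O)C(Br)=CC1=O | intermediate
4 | 3-methylbut-2-enal | CC(C)=CC=O | starting material
5 | (E)-1-(tert-butyldimethylsilyloxy)-3-methylbuta-1,3-diene | C=C(C)/C=C/O[Si](C)(C)C(C)(C)C | intermediate
6 | (4aR,5R,8aR)-4a-bromo-5-(tert-butyldimethylsilyloxy)-2,7-dimethyl-4a,5,8,8a-tetrahydronaphthalene-1,4-dione; cis-fused, silyloxy trans to bromine (target locants 2R,7R,8R) | O=C1C(C)=CC(=O)[C@]2(Br)[C@H](O[Si](C)(C)C(C)(C)C)C=C(C)C[C@H]12 | intermediate
7 | 1-(tert-butyldimethylsilyloxy)-1-methoxyethene | C=C(OC)O[Si](C)(C)C(C)(C)C | starting material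
8 | cis-fused enedione ester: adduct 6 with CH2CO2Me in place of bromine at ring-fusion carbon C7 (2S,7S,8R) | O=C1C(C)=CC(=O)[C@]2(CC(=O)OC)[C@H](O[Si](C)(C)C(C)(C)C)C=C(C)C[C@H]12 | intermediate
9 | cis-fused saturated 3,6-dione ester: 8 with C4–C5 reduced (2S,7S,8R; C4 epimers) | O=C1C(C)CC(=O)[C@]2(CC(=O)OC)[C@H](O[Si](C)(C)C(C)(C)C)C=C(C)C[C@H]12 | intermediate
10 | C10 tertiary alcohol: 9 hydrated at C9=C10 with the C10 hydroxyl trans to the C8 silyloxy group (2S,7S,8R,10S; C4 epimers) | O=C1C(C)CC(=O)[C@]2(CC(=O)OC)[C@H](O[Si](C)(C)C(C)(C)C)C[C@@](C)(O)C[C@H]12 | intermediate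
11 | cis-fused 3,6,10-tris(trimethylsilyloxy)-8-(tert-butyldimethylsilyloxy) decalin-3,5-diene bearing CH2CO2Me at C7 (2S,7S,8R,10S) | C[Si](C)(C)OC1=C(C)C=C(O[Si](C)(C)C)[C@]2(CC(=O)OC)[C@H](O[Si](C)(C)C(C)(C)C)C[C@@](C)(O[Si](C)(C)C)C[C@H]12 | intermediate
12 | methyl 2-[(8R,10S)-8-(tert-butyldimethylsilyloxy)-4,10-dimethyl-3,6,10-tris(trimethylsilyloxy)cyclodeca-2,4,6-trien-7-yl]acetate; ring-cis at C2=C3 and C4=C5, ring-trans at C6=C7 | C1/C=C(O[Si](C)(C)C)\C(C)=C/C(O[Si](C)(C)C)=C(\CC(=O)OC)[C@H](O[Si](C)(C)C(C)(C)C)C[C@@]1(C)O[Si](C)(C)C | intermediate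
13 | C2-phenylselanyl C3 ketone retaining the C6 trimethylsilyl enol ether and the C10 trimethylsilyl ether (C2 epimers) | C1C([Se]c2ccccc2)C(=O)/C(C)=C\C(O[Si](C)(C)C)=C(/CC(=O)OC)[C@H](O[Si](C)(C)C(C)(C)C)C[C@@]1(C)O[Si](C)(C)C | intermediate
14 | methyl 2-[(3S,7R,8R,10R)-8-(tert-butyldimethylsilyloxy)-3-methoxy-4,10-dimethyl-6-oxo-2-(phenylselanyl)-3,10-epoxycyclodec-4-en-7-yl]acetate; C4=C5 cis, H-7 cis to H-8, C2 epimers | C[C@@]12CC([Se]c3ccccc3)[C@@](OC)(O1)/C(C)=C\C(=O)[C@H](CC(=O)OC)[C@H](O[Si](C)(C)C(C)(C)C)C2 | intermediate
15 | C6 hydroxy ester from 14, C6 hydroxyl cis to the C7 side chain | C[C@@]12CC([Se]c3ccccc3)[C@@](OC)(O1)/C(C)=C\[C@H](O)[C@H](CC(=O)OC)[C@H](O[Si](C)(C)C(C)(C)C)C2 | intermediate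
16 | (3S,6S,7S,8R,10R)-8-(tert-butyldimethylsilyloxy)-3-methoxy-2-(phenylselanyl)-3,10-epoxygermacr-4-en-12,6-olide; cis-fused lactone, C2 epimers | C[C@@]12CC([Se]c3ccccc3)[C@@](OC)(O1)/C(C)=C\[C@@H]4OC(=O)C[C@@H]4[C@H](O[Si](C)(C)C(C)(C)C)C2 | intermediate
17 | selenoxide of 16 | C[C@@]12CC([Se](=O)c3ccccc3)[C@@](OC)(O1)/C(C)=C\[C@@H]4OC(=O)C[C@@H]4[C@H](O[Si](C)(C)C(C)(C)C)C2 | intermediate
18 | (3R,6S,7S,8R,10R)-8-(tert-butyldimethylsilyloxy)-3-methoxy-3,10-epoxygermacra-1,4-dien-12,6-olide; both ring alkenes cis, C1=C2 inside the dihydrofuran | C[C@@]12C=C[C@@](OC)(O1)/C(C)=C\[C@@H]3OC(=O)C[C@@H]3[C@H](O[Si](C)(C)C(C)(C)C)C2 | intermediate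
19 | N,N-dimethylmethyleneiminium iodide (Eschenmoser's salt) | C=[N+](C)C.[I-] | starting material
20 | 11-(dimethylaminomethyl) derivative of 18 (C11 epimers) | C[C@@]12C=C[C@@](OC)(O1)/C(C)=C\[C@@H]3OC(=O)C(CN(C)C)[C@@H]3[C@H](O[Si](C)(C)C(C)(C)C)C2 | intermediate
21 | C8 alcohol from 20 (3R,6S,7R,8R,10R) | C[C@@]12C=C[C@@](OC)(O1)/C(C)=C\[C@@H]3OC(=O)C(CN(C)C)[C@@H]3[C@H](O)C2 | intermediate
22 | (E)-2-methylbut-2-enoyl chloride (tigloyl chloride) | C/C=C(\C)C(=O)Cl | starting material
23 | C8 tiglate of 21 | C[C@@]12C=C[C@@](OC)(O1)/C(C)=C\[C@@H]3OC(=O)C(CN(C)C)[C@@H]3[C@H](OC(=O)/C(C)=C/C)C2 | intermediate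
24 | C3 hemiketal (3-hydroxy-3,10-epoxide) from 23 | C[C@@]12C=C[C@@](O)(O1)/C(C)=C\[C@@H]3OC(=O)C(CN(C)C)[C@@H]3[C@H](OC(=O)/C(C)=C/C)C2 | intermediate
25 | (3R,6S,7R,8R,10R)-13-(dimethylamino)-3,10-dihydroxy-8-tigloyloxygermacra-1Z,4Z-dien-12,6-olide (C11 epimers) | CN(C)CC1C(=O)O[C@H]2/C=C(/C)[C@H](O)/C=C\[C@](C)(O)C[C@@H](OC(=O)/C(C)=C/C)[C@@H]12 | intermediate
26 | trimethylammonium iodide of 25 | C[N+](C)(C)CC1C(=O)O[C@H]2/C=C(/C)[C@H](O)/C=C\[C@](C)(O)C[C@@H](OC(=O)/C(C)=C/C)[C@@H]12.[I-] | intermediate
27 | CNP0262559.2: (3R,6S,7R,8R,10R)-3,10-dihydroxy-8-tigloyloxygermacra-1Z,4Z,11(13)-trien-12,6-olide | C=C1C(=O)O[C@H]2/C=C(/C)[C@H](O)/C=C\[C@](C)(O)C[C@@H](OC(=O)/C(C)=C/C)[C@@H]12 | target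

**Step count**
Total: 18 steps. Longest linear sequence: 17 steps (1 → 27 through steps 1, 2 and 4–18; step 3 is a one-step branch).

**Steps most likely to fail**

Step 9. The ring-trans triene may reclose thermally (disrotatory, to a trans-fused diene) or revert photochemically faster than it can be drained, so that little open material reaches the trap.

Step 10. The selenium electrophile may fail to discriminate between the two enol ethers, or reclosure may outrun the trap, giving mixtures. The fallback sets out from 12 and returns at 18. A Saegusa–Ito dehydrogenation (Pd(OAc)2, MeCN, −40 → 0 °C) acts only on the enol ether with an unhindered α-carbon and β-hydrogens (C2=C3). Methanolic PPTS then removes the remaining silyl groups to give the (1E,4Z)-dienone keto ester F1, whose 1Z isomer, if formed, closes at once. Irradiation of F1 at 350 nm in MeOH with PPTS isomerises C1=C2, and the Z isomer is drained by addition of the C10 hydroxyl to C3 as the methoxy dihydrofuran keto ester F2. Reduction and lactonisation of F2 under the conditions of step 11 give 18.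

Step 11. Hydride may add to the other face of C6, or C7 may have settled as the other epimer, so that a trans-fused lactone results. The fallback sets out from 14 and returns at 16. The 6-epimeric trans-fused lactone F3 obtained from the reduction is opened with LiOH (THF/H2O) to the hydroxy acid F4. F4 is closed under Mitsunobu conditions (PPh3, DIAD, toluene, high dilution), where the carboxylate displaces the activated C6 oxygen with inversion and gives the cis-fused lactone 16. If the C7 epimer ratio is the cause, 14 is first equilibrated with DBU.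

**Further compounds**
F1 | step 10 | methyl 2-[(7R,8R,10R)-8-(tert-butyldimethylsilyloxy)-10-hydroxy-4,10-dimethyl-3,6-dioxocyclodeca-1E,4Z-dien-7-yl]acetate | C[C@]1(O)/C=C/C(=O)/C(C)=C\C(=O)[C@H](CC(=O)OC)[C@H](O[Si](C)(C)C(C)(C)C)C1
F2 | step 10 | methoxy dihydrofuran keto ester: 14 with C1=C2 in place of the selanyl group (3R,7R,8R,10R) | C[C@@]12C=C[C@@](OC)(O1)/C(C)=C\C(=O)[C@H](CC(=O)OC)[C@H](O[Si](C)(C)C(C)(C)C)C2
F3 | step 11 | 6-epimer of 16 with trans-fused lactone | C[C@@]12CC([Se]c3ccccc3)[C@@](OC)(O1)/C(C)=C\[C@H]4OC(=O)C[C@@H]4[C@H](O[Si](C)(C)C(C)(C)C)C2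
F4 | step 11 | 6-epi hydroxy acid from F3 | C[C@@]12CC([Se]c3ccccc3)[C@@](OC)(O1)/C(C)=C\[C@@H](O)[C@H](CC(=O)O)[C@H](O[Si](C)(C)C(C)(C)C)C2
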